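**Retrosynthetic overview** (compound numbers are assigned in the forward route below)
1. Target ⇒ its 3,5-diallyl analogue by two alkene cross-metatheses with 2-methyl-2-butene (allyl → prenyl); the two OMe groups ⇒ selective O-methylation of 3,5-diallyl-2,4,6-trihydroxybenzophenone, leaving the ketone-chelated OH free.
2. The two C-allyl groups ⇒ double aromatic Claisen rearrangement of the 4,6-bis(allyl ether) of 2,4,6-trihydroxybenzophenone; C3 and C5 are the only free ring positions, so all pathways converge.
3. Ring B (the phloroglucinol ring) ⇒ intramolecular Claisen cyclisation (C6 onto the C1 ester) of methyl 3,5,7-trioxo-7-phenylheptanoate.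
4. Key C–C bond (the later aryl–C=O bond) ⇒ intermolecular Claisen condensation of methyl benzoate with the trianion of methyl 3,5-dioxohexanoate, itself made from dehydroacetic acid.
5. Ring order: ring A (phenyl) is bought in methyl benzoate; ring B is the only ring built, directly after the key condensation.

Assumption: the target has no stereocentre and no stereogenic double bond, so it is achiral and no stereocontrol is needed.

**Route**

Step 1
Reactants: 1 dehydroacetic acid (3-acetyl-4-hydroxy-6-methyl-2H-pyran-2-one)
Product: 3 methyl 3,5-dioxohexanoate, via methyl 2-acetyl-3,5-dioxohexanoate 2 (not isolated)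
Conditions: Mg(OMe)2 (2.2 equiv, commercial solution), MeOH, reflux, 6 h; then cold dilute aq HCl
Reagents that add atoms: methanol, CO (delivered as magnesium methoxide Mg(OMe)2, C[O-].C[O-].[Mg+2])
Why: Methoxide opens the enol lactone to the 2-acetyl β-keto ester, which is deacetylated by retro-Claisen cleavage to the stable magnesium chelate of 3 (lactone methanolysis/retro-Claisen sequence; no stereocentre formed).

Step 2
Reactants: 3 methyl 3,5-dioxohexanoate (2.0 equiv); 4 methyl benzoate (1.0 equiv)
Product: 6 methyl 3,5,7-trioxo-7-phenylheptanoate, via trilithium trianion of methyl 3,5-dioxohexanoate 5 (not isolated)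
Conditions: LiN(iPr)2 (6.2 equiv, commercial solution), THF, −78 → 0 °C, 1 h; then 4, 0 → 25 °C, 12 h; then cold dilute aq HCl
Reagents that add atoms: none
Why: Intermolecular Claisen condensation in which the terminal, most nucleophilic carbanion of the trianion attacks the non-enolisable ester 4 and forms the future aryl–carbonyl bond, the excess trianion serving as base for the more acidic product (no stereocentre).

Step 3
Reactants: 6 methyl 3,5,7-trioxo-7-phenylheptanoate
Product: 8 (2,4,6-trihydroxyphenyl)(phenyl)methanone, via 2-benzoylcyclohexane-1,3,5-trione 7 (not isolated)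
Conditions: KOH (2 mol/L in water, excess), N2, 25 °C, 16 h; then aq HCl to pH 2
Reagents that add atoms: none
Why: Intramolecular Claisen (Dieckmann-type) cyclisation of C6 onto the C1 ester closes ring B, and irreversible tautomerisation of the cyclic triketone to the phloroglucinol drives it to completion (no stereocentre).

Step 4
Reactants: 8 (2,4,6-trihydroxyphenyl)(phenyl)methanone
Product: 9 [2-hydroxy-4,6-bis(prop-2-en-1-yloxy)phenyl](phenyl)methanone
Conditions: allyl bromide (2.1 equiv), K2CO3 (2.2 equiv), acetone, reflux, 8 h
Reagents that add atoms: allyl bromide, C=CCBr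
Why: Williamson etherification alkylates the 4-OH and one ortho OH, while the remaining OH is hydrogen-bonded to the ketone and resists K2CO3/acetone, as in the analogous phloroacetophenone dialkylations.

Step 5
Reactants: 9 [2-hydroxy-4,6-bis(prop-2-en-1-yloxy)phenyl](phenyl)methanone
Product: 10 (3,5-diallyl-2,4,6-trihydroxyphenyl)(phenyl)methanone
Conditions: N,N-diethylaniline, N2, 200 °C (sealed tube), 5 h
Reagents that add atoms: none
Why: Double aromatic Claisen rearrangement ([3,3]-sigmatropic) delivers each unsubstituted allyl group to C3 or C5, either directly ortho or by ortho shift to a blocked carbon followed by Cope shift to para, so every pathway converges on symmetric 10.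

Step 6
Reactants: 10 (3,5-diallyl-2,4,6-trihydroxyphenyl)(phenyl)methanone
Product: 11 (3,5-diallyl-2-hydroxy-4,6-dimethoxyphenyl)(phenyl)methanone
Conditions: Me2SO4 (2.1 equiv), K2CO3 (2.5 equiv), acetone, reflux, 6 h
Reagents that add atoms: dimethyl sulfate, COS(=O)(=O)OC
Why: Selective Williamson O-methylation with a hard electrophile takes the 4-OH and one ortho OH, and the last OH stays free because it is chelated to the benzoyl carbonyl (the xanthoxylin/hydrocotoin pattern).

Step 7
Reactants: 11 (3,5-diallyl-2-hydroxy-4,6-dimethoxyphenyl)(phenyl)methanone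
Product: 12 [2-hydroxy-4,6-dimethoxy-3,5-bis(3-methylbut-2-en-1-yl)phenyl](phenyl)methanone (target)
Conditions: second-generation Grubbs catalyst RuCl2(=CHPh)(H2IMes)(PCy3) (5 mol %), 2-methyl-2-butene (large excess), CH2Cl2, 40 °C (sealed), 12 h
Reagents that add atoms: 2-methyl-2-butene, CC=C(C)C
Why: Olefin cross-metathesis of both terminal allyl groups with excess 2-methyl-2-butene exchanges =CH2 for =CMe2 to give the two prenyl groups, with no E/Z issue because the new alkene terminus carries two methyl groups, and the chelated phenol and diaryl ketone are tolerated.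

**Compound list**
1 | dehydroacetic acid (3-acetyl-4-hydroxy-6-methyl-2H-pyran-2-one) | CC(=O)C1=C(O)C=C(C)OC1=O | starting material
2 | methyl 2-acetyl-3,5-dioxohexanoate (not isolated) | COC(=O)C(C(C)=O)C(=O)CC(C)=O | intermediate
3 | methyl 3,5-dioxohexanoate | COC(=O)CC(=O)CC(C)=O | intermediate
4 | methyl benzoate | COC(=O)c1ccccc1 | starting material
5 | trilithium trianion of methyl 3,5-dioxohexanoate (not isolated) | [Li+].[Li+].[Li+].C=C([O-])C=C([O-])C=C([O-])OC | intermediate
6 | methyl 3,5,7-trioxo-7-phenylheptanoate | COC(=O)CC(=O)CC(=O)CC(=O)c1ccccc1 | intermediate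
7 | 2-benzoylcyclohexane-1,3,5-trione (not isolated) | O=C1CC(=O)C(C(=O)c2ccccc2)C(=O)C1 | intermediate
8 | (2,4,6-trihydroxyphenyl)(phenyl)methanone | O=C(c1ccccc1)c1c(O)cc(O)cc1O | intermediate
9 | [2-hydroxy-4,6-bis(prop-2-en-1-yloxy)phenyl](phenyl)methanone | C=CCOc1cc(O)c(C(=O)c2ccccc2)c(OCC=C)c1 | intermediate
10 | (3,5-diallyl-2,4,6-trihydroxyphenyl)(phenyl)methanone | C=CCc1c(O)c(CC=C)c(O)c(C(=O)c2ccccc2)c1O | intermediate
11 | (3,5-diallyl-2-hydroxy-4,6-dimethoxyphenyl)(phenyl)methanone | COc1c(CC=C)c(O)c(C(=O)c2ccccc2)c(OC)c1CC=C | intermediate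
12 | [2-hydroxy-4,6-dimethoxy-3,5-bis(3-methylbut-2-en-1-yl)phenyl](phenyl)methanone | COc1c(CC=C(C)C)c(O)c(C(=O)c2ccccc2)c(OC)c1CC=C(C)C | target

**Totals**
Total step count: 7. Longest linear sequence: 7 steps (1 → 3 → 6 → 8 → 9 → 10 → 11 → 12).

**Steps most likely to fail, with fallbacks**

Step 2 (polyanion acylation; proton transfer to the product or self-condensation may cut the yield). The fallback sets out from 4 and comes back at 6. Compound 4 is condensed with the sodium enolate of acetylacetone (pentane-2,4-dione; NaH, 1,2-dimethoxyethane, reflux) in a terminal Claisen acylation that gives 1-phenylhexane-1,3,5-trione F1. Its trianion (LiN(iPr)2, 3.1 equiv, THF, 0 °C) is carboxylated at the terminal methyl with CO2 to give 7-phenyl-3,5,7-trioxoheptanoic acid F2. Brief treatment with diazomethane (Et2O, 0 °C) esterifies the acid to 6.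

Step 3 (ester saponification followed by aldol-mode closure to a resorcylic acid can compete with the Claisen mode). The fallback sets out from 6 and comes back at 8. Compound 6 is lactonised without base (toluene, reflux, methanol distilled off) to the crystalline 4-hydroxy-6-(2-oxo-2-phenylethyl)-2H-pyran-2-one F3. Mg(OMe)2 in MeOH at reflux then opens the lactone inside a magnesium chelate of the trioxo chain, with no hydroxide present, and the C6 carbanion closes onto the regenerated ester in the Claisen mode to give 8 after acidification.

Step 5 (double thermal rearrangement at 200 °C; incomplete migration or cyclisation of the o-allylphenols to dihydrobenzofurans is possible). The fallback sets out from 8 and comes back at 12. Direct double C-prenylation of the phloroglucinol anion of 8 (prenyl bromide, 2.2 equiv, DBU, THF, 0 → 25 °C) gives [2,4,6-trihydroxy-3,5-bis(3-methylbut-2-en-1-yl)phenyl](phenyl)methanone F4 after chromatographic removal of mono- and O-prenylated material. Me2SO4 (2.1 equiv)/K2CO3 in acetone then methylates the two unchelated hydroxyls to give 12, which makes steps 4 to 7 unnecessary at the cost of a lower-yielding prenylation.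

**Further compounds**
F1 | step 2 | 1-phenylhexane-1,3,5-trione | CC(=O)CC(=O)CC(=O)c1ccccc1
F2 | step 2 | 7-phenyl-3,5,7-trioxoheptanoic acid | OC(=O)CC(=O)CC(=O)CC(=O)c1ccccc1
F3 | step 3 | 4-hydroxy-6-(2-oxo-2-phenylethyl)-2H-pyran-2-one | O=C1C=C(O)C=C(CC(=O)c2ccccc2)O1
F4 | step 5 | [2,4,6-trihydroxy-3,5-bis(3-methylbut-2-en-1-yl)phenyl](phenyl)methanone | CC(C)=CCc1c(O)c(CC=C(C)C)c(O)c(C(=O)c2ccccc2)c1O
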